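The ten-membered ring is a cyclodeca-1,3,5-triene (C10=C1–C2=C3–C4=C5 in clerodane numbering, with C6–C9 saturated), which is the open valence isomer of a bicyclo[4.4.0]deca-2,4-diene. The plan rests on cleaving a transannular C5–C10 bond. A cis-fused hexalin (cyclohexadiene ring A fused to cyclohexane ring B) is ring-expanded by photochemical conrotatory 6π opening. This forms the macrocycle and sets the 1(10)E,2Z,4Z geometry in one operation. It also erases C5 and C10, so both cis-fused diastereomers converge. The precursor, a cis-clerodadiene acetoxy acid, comes from a cuprate-derived cyclohexene (C8 and C9 set) by an intramolecular 2-pyrone Diels–Alder/CO2 extrusion.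

Key step: step 9

Remarks:
- Numbering: clerodane numbering is used for the carbocycle throughout. C5 bears C19H2OAc, C4 bears C18O2H, C8 bears the C17 methyl, and C9 bears the C20 methyl and the C11–C12 furylethyl chain.
- Assumption: the (E)-CH=CH unit of the ten-membered ring can swing through the ring at ambient temperature, as in trans-cyclodecene. The ring conformers then interconvert and the product is fully defined by C8, C9 and the three alkene geometries.
- Starting materials: compounds 1, 5, 9 and 11 are taken as catalogue compounds.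

Step 1
Reactants: 1 3,4-dimethylanisole
Product: 3 3,4-dimethylcyclohex-3-en-1-one, via 1-methoxy-4,5-dimethylcyclohexa-1,4-diene 2 (not isolated)
Conditions: Li, liq. NH3, t-BuOH, THF, −78 → −33 °C; then (CO2H)2, MeOH/H2O, rt
Reagents that add atoms: water, O
Why: Birch reduction of the anisole gives the 1-methoxy-1,4-diene with both methyl groups on the second alkene, and mild oxalic-acid hydrolysis of the enol ether (carbonyl oxygen from water) should stop at the non-conjugated β,γ-enone; no stereocentre is formed.

Step 2
Reactants: 3 3,4-dimethylcyclohex-3-en-1-one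
Product: 4 (R)-3,4-dimethylcyclohex-2-en-1-one
Conditions: cinchona-derived chiral primary amine (10 mol %, the pseudo-enantiomer leading to the R enone), carboxylic acid co-catalyst, toluene, −25 °C
Reagents that add atoms: none
Why: Catalytic enantioselective olefin isomerisation, in which the amine forms an iminium ion, α-deprotonation gives a dienamine and face-selective γ-protonation sets ring C4 (C8 of the target) as R, with conjugation as the driving force.

Step 3
Reactants: 4 (R)-3,4-dimethylcyclohex-2-en-1-one; 5 3-(2-bromoethyl)furan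
Product: 8 (3S,4R)-3-[2-(furan-3-yl)ethyl]-3,4-dimethylcyclohex-1-en-1-yl trifluoromethanesulfonate, via furylethylmagnesium bromide 6 (not isolated), via bromomagnesium enolate 7 (not isolated)
Conditions: Mg, THF; CuBr·SMe2 (10 mol %), 4, THF, −40 → 0 °C; then N-(5-chloropyridin-2-yl)triflimide, −78 °C → rt
Reagents that add atoms: N-(5-chloropyridin-2-yl)-1,1,1-trifluoro-N-(trifluoromethylsulfonyl)methanesulfonamide, FC(F)(F)S(=O)(=O)N(c1ccc(Cl)cn1)S(=O)(=O)C(F)(F)F; magnesium, [Mg] (into 6 and 7 only)
Why: Copper-catalysed conjugate addition of the Grignard reagent creates the quaternary C9 with the furylethyl group entering trans to the adjacent C8 methyl (the usual approach anti to the 4-substituent of a cyclohexenone, hence cis-dimethyl, 9S), and the regiodefined magnesium enolate is O-sulfonylated to fix the C5=C10 alkene.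

Step 4
Reactants: 8 (3S,4R)-3-[2-(furan-3-yl)ethyl]-3,4-dimethylcyclohex-1-en-1-yl trifluoromethanesulfonate; 9 (tributylstannyl)methanol
Product: 10 [(3S,4R)-3-[2-(furan-3-yl)ethyl]-3,4-dimethylcyclohex-1-en-1-yl]methanol
Conditions: Pd(PPh3)4 (5 mol %), LiCl (3 equiv), 1,4-dioxane, 100 °C
Reagents that add atoms: none
Why: Stille cross-coupling of an alkenyl triflate with a hydroxymethylstannane, with LiCl assisting transmetalation, installs C19 without moving the alkene and leaves C8 and C9 untouched.

Step 5
Reactants: 10 [(3S,4R)-3-[2-(furan-3-yl)ethyl]-3,4-dimethylcyclohex-1-en-1-yl]methanol; 11 2-oxo-2H-pyran-3-carboxylic acid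
Product: 12 [(3S,4R)-3-[2-(furan-3-yl)ethyl]-3,4-dimethylcyclohex-1-en-1-yl]methyl 2-oxo-2H-pyran-3-carboxylate
Conditions: EDC·HCl, DMAP (10 mol %), CH2Cl2, 0 °C → rt
Reagents that add atoms: none
Why: Carbodiimide (Steglich-type) esterification of an unhindered primary allylic alcohol; no stereocentre is involved.

Step 6
Reactants: 12 [(3S,4R)-3-[2-(furan-3-yl)ethyl]-3,4-dimethylcyclohex-1-en-1-yl]methyl 2-oxo-2H-pyran-3-carboxylate
Product: 14 cis-fused diene lactone (5S,8R,9S,10S)-15,16-epoxycleroda-1,3,13(16),14-tetraen-18,19-olide, via CO2-bridged cycloadduct 13 (not isolated)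
Conditions: o-dichlorobenzene (0.01 M), BHT (cat.), 160 °C, sealed tube
Reagents that add atoms: none
Why: Intramolecular inverse-electron-demand Diels–Alder reaction of the electron-poor 3-acyl-2-pyrone with the tethered trisubstituted alkene, followed by retro-Diels–Alder loss of CO2, should give the homoannular diene; suprafacial addition to the ring alkene forces the new C5 and C10 centres cis, and addition anti to the pseudo-axial C9 methyl should favour the isomer drawn, although its 5,10-bis-epimer would be carried on equally because step 9 erases both centres.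

Step 7
Reactants: 14 cis-fused diene lactone
Product: 17 allyl (5S,8R,9S,10S)-19-acetoxy-15,16-epoxycleroda-1,3,13(16),14-tetraen-18-oate, via potassium hydroxy carboxylate 15 (not isolated), via hydroxy allyl ester 16 (not isolated)
Conditions: KOH (1.05 equiv), THF/H2O, rt; evaporate; allyl bromide, DMF, 0 °C → rt; then Ac2O, Et3N, DMAP (cat.), 0 °C
Reagents that add atoms: potassium hydroxide, [K+].[OH-]; allyl bromide, C=CCBr; acetic anhydride, CC(=O)OC(C)=O
Why: Saponification of the lactone, SN2 O-alkylation of the carboxylate and DMAP-catalysed acetylation are run without isolation so that the C19 hydroxyl is capped before the hydroxy ester can re-lactonise; no stereocentre is touched.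

Step 8
Reactants: 17 allyl (5S,8R,9S,10S)-19-acetoxy-15,16-epoxycleroda-1,3,13(16),14-tetraen-18-oate
Product: 18 (5S,8R,9S,10S)-19-acetoxy-15,16-epoxycleroda-1,3,13(16),14-tetraen-18-oic acid
Conditions: Pd(PPh3)4 (5 mol %), morpholine (3 equiv), THF, rt
Reagents that add atoms: none
Why: Tsuji–Trost-type deallylation, in which Pd(0) ionises only the allyl ester (the C19 acetate is neopentyl, not allylic) and morpholine traps the π-allyl complex, frees the acid under neutral conditions.

Step 9
Reactants: 18 (5S,8R,9S,10S)-19-acetoxy-15,16-epoxycleroda-1,3,13(16),14-tetraen-18-oic acid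
Product: 19 (1(10)E,2Z,4Z,8R,9S)-19-acetoxy-15,16-epoxy-5,10-secocleroda-1(10),2,4,13(16),14-pentaen-18-oic acid (target)
Conditions: hν (300 nm, Pyrex), degassed Et2O, −40 °C, partial conversion with recycling of 18
Reagents that add atoms: none
Why: Direct excitation of the homoannular dienoic acid should trigger a conrotatory 6π electrocyclic ring opening that cleaves the C5–C10 bond shared by rings A and B, so the ten-membered ring arises by ring expansion (fission of the zero-atom bridge of the bicyclo[4.4.0] system) and not by an end-to-end closure. The closest known reaction type is the photochemical opening of hexalin-type cyclohexa-1,3-dienes to cyclodeca-1,3,5-trienes (the provitamin D to previtamin D type). No stereocentre is created; C8 and C9 are untouched and C5 and C10 become sp2, so both cis-fused isomers of 18 should give the same triene. Conrotation of a cis-fused diene must deliver one E and two Z ring alkenes, and the sense that turns H-10 inward and C9 outward (C6 inward, C19 outward) is the only one that avoids an E-tetrasubstituted C4=C5 in a ten-membered ring, which gives 1(10)E,2Z,4Z with CH2OAc and CO2H cis. The step needs chemoselectivity against secondary photoreactions of the triene and against thermal disrotatory re-closure, which low temperature, the 300 nm cut-off and partial conversion should secure.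

Compound list
1 | 3,4-dimethylanisole | COc1ccc(C)c(C)c1 | starting material
2 | 1-methoxy-4,5-dimethylcyclohexa-1,4-diene | COC1=CCC(C)=C(C)C1 | intermediate (not isolated)
3 | 3,4-dimethylcyclohex-3-en-1-one | CC1=C(C)CC(=O)CC1 | intermediate
4 | (R)-3,4-dimethylcyclohex-2-en-1-one | C[C@@H]1CCC(=O)C=C1C | intermediate
5 | 3-(2-bromoethyl)furan | BrCCc1ccoc1 | starting material
6 | [2-(furan-3-yl)ethyl]magnesium bromide | Br[Mg]CCc1ccoc1 | intermediate (not isolated)
7 | bromomagnesium (3S,4R)-3-[2-(furan-3-yl)ethyl]-3,4-dimethylcyclohex-1-en-1-olate | Br[Mg]OC1=C[C@@](C)(CCc2ccoc2)[C@H](C)CC1 | intermediate (not isolated)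
8 | (3S,4R)-3-[2-(furan-3-yl)ethyl]-3,4-dimethylcyclohex-1-en-1-yl trifluoromethanesulfonate | FC(F)(F)S(=O)(=O)OC1=C[C@@](C)(CCc2ccoc2)[C@H](C)CC1 | intermediate
9 | (tributylstannyl)methanol | CCCC[Sn](CO)(CCCC)CCCC | starting material
10 | [(3S,4R)-3-[2-(furan-3-yl)ethyl]-3,4-dimethylcyclohex-1-en-1-yl]methanol | OCC1=C[C@@](C)(CCc2ccoc2)[C@H](C)CC1 | intermediate
11 | 2-oxo-2H-pyran-3-carboxylic acid | OC(=O)C1=CC=COC1=O | starting material
12 | [(3S,4R)-3-[2-(furan-3-yl)ethyl]-3,4-dimethylcyclohex-1-en-1-yl]methyl 2-oxo-2H-pyran-3-carboxylate | O=C(OCC1=C[C@@](C)(CCc2ccoc2)[C@H](C)CC1)C1=CC=COC1=O | intermediate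
13 | CO2-bridged cycloadduct (2-oxabicyclo[2.2.2]oct-5-en-3-one; new bonds C4–C5 and C1–C10, O–C(=O) bridge from C1 to C4, γ-lactone C18–O–C19, ring B on the side of the etheno bridge) | C1=C[C@H]3[C@H]2[C@@](C)(CCc4ccoc4)[C@H](C)CC[C@@]2(COC2=O)[C@]12C(=O)O3 | intermediate (not isolated)
14 | (5S,8R,9S,10S)-15,16-epoxycleroda-1,3,13(16),14-tetraen-18,19-olide (5,10-cis; H-10, C19, C17 and C20 on one face) | C1=C[C@H]2[C@@](C)(CCc3ccoc3)[C@H](C)CC[C@@]2(COC2=O)C2=C1 | intermediate
15 | potassium (5S,8R,9S,10S)-19-hydroxy-15,16-epoxycleroda-1,3,13(16),14-tetraen-18-oate | C1=C[C@H]2[C@@](C)(CCc3ccoc3)[C@H](C)CC[C@@]2(CO)C(C([O-])=O)=C1.[K+] | intermediate (not isolated)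
16 | allyl (5S,8R,9S,10S)-19-hydroxy-15,16-epoxycleroda-1,3,13(16),14-tetraen-18-oate | C1=C[C@H]2[C@@](C)(CCc3ccoc3)[C@H](C)CC[C@@]2(CO)C(C(=O)OCC=C)=C1 | intermediate (not isolated)
17 | allyl (5S,8R,9S,10S)-19-acetoxy-15,16-epoxycleroda-1,3,13(16),14-tetraen-18-oate | C1=C[C@H]2[C@@](C)(CCc3ccoc3)[C@H](C)CC[C@@]2(COC(C)=O)C(C(=O)OCC=C)=C1 | intermediate
18 | (5S,8R,9S,10S)-19-acetoxy-15,16-epoxycleroda-1,3,13(16),14-tetraen-18-oic acid | C1=C[C@H]2[C@@](C)(CCc3ccoc3)[C@H](C)CC[C@@]2(COC(C)=O)C(C(=O)O)=C1 | intermediate
19 | (1(10)E,2Z,4Z,8R,9S)-19-acetoxy-15,16-epoxy-5,10-secocleroda-1(10),2,4,13(16),14-pentaen-18-oic acid | CC(=O)OC/C1=C(C(=O)O)/C=C\C=C\[C@@](C)(CCc2ccoc2)[C@H](C)CC1 | target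

Total step count: 9. Longest linear sequence: 9 steps (1 → 19); 5, 9 and 11 enter as purchased building blocks.

Steps most likely to fail

1. Step 9. The excited diene may decay unproductively or open in a conrotatory sense that is controlled only by strain. The triene also absorbs and may undergo secondary E/Z isomerisation or photochemical re-closure, so a photostationary mixture could result. The fallback sets out from 14 and comes back at 19. Lactone 14 would be irradiated under the same conditions to give the seco-butenolide F1. Its five-membered lactone ties C19 to C18, so conrotation can only give the ring-Z C4=C5 and therefore the E C1=C10. The butenolide would then be opened with KOH to the potassium hydroxy carboxylate F2. This would be O-alkylated with 2-(trimethylsilyl)ethoxymethyl chloride to the hydroxy SEM ester F3 and acetylated in the same flask (Ac2O, DMAP) to the acetoxy SEM ester F4. MgBr2·OEt2 would finally remove the SEM group to give 19 without touching the allylic acetate.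

2. Step 6. The ester tether prefers the rotamer that keeps pyrone and alkene apart, and the trisubstituted alkene next to the quaternary C9 is hindered. Cycloaddition may therefore be slower than thermal decomposition or 1,5-hydrogen shift of the diene. The fallback sets out from 10 and comes back at 14. Alcohol 10 would be esterified with propiolic acid (DCC) to the propiolate F5, a 1,6-enyne. A cationic Rh(I)/bisphosphine-catalysed [2+2+2] cycloaddition with acetylene would then assemble ring A on the metal (oxidative cyclisation of the enyne, insertion of acetylene, reductive elimination) and deliver the cis-fused diene lactone 14 directly.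

3. Step 7. The hydroxy ester may re-lactonise before the hydroxyl is acetylated, or the alcohol may be O-allylated. The fallback sets out from 14 and comes back at 18, bypassing 17 and step 8. Lactone 14 would be opened with Me3Al/MeNH(OMe)·HCl to the hydroxy N-methoxy-N-methylamide F6 and acetylated (Ac2O, pyridine) to the acetoxy amide F7. Reduction with Cp2Zr(H)Cl, which spares the acetate, would give the acetoxy dienal F8. Pinnick oxidation (NaClO2, NaH2PO4, 2-methyl-2-butene) would then give acid 18.

Further compounds
F1 | step 9 | (1(10)E,2Z,4Z,8R,9S)-15,16-epoxy-5,10-secocleroda-1(10),2,4,13(16),14-pentaen-18,19-olide | O=C1OCC2=C1/C=C\C=C\[C@@](C)(CCc3ccoc3)[C@H](C)CC2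
F2 | step 9 | potassium (1(10)E,2Z,4Z,8R,9S)-19-hydroxy-15,16-epoxy-5,10-secocleroda-1(10),2,4,13(16),14-pentaen-18-oate | OC/C1=C(C([O-])=O)/C=C\C=C\[C@@](C)(CCc2ccoc2)[C@H](C)CC1.[K+]
F3 | step 9 | [2-(trimethylsilyl)ethoxy]methyl (1(10)E,2Z,4Z,8R,9S)-19-hydroxy-15,16-epoxy-5,10-secocleroda-1(10),2,4,13(16),14-pentaen-18-oate | OC/C1=C(C(=O)OCOCC[Si](C)(C)C)/C=C\C=C\[C@@](C)(CCc2ccoc2)[C@H](C)CC1
F4 | step 9 | [2-(trimethylsilyl)ethoxy]methyl (1(10)E,2Z,4Z,8R,9S)-19-acetoxy-15,16-epoxy-5,10-secocleroda-1(10),2,4,13(16),14-pentaen-18-oate | CC(=O)OC/C1=C(C(=O)OCOCC[Si](C)(C)C)/C=C\C=C\[C@@](C)(CCc2ccoc2)[C@H](C)CC1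
F5 | step 6 | [(3S,4R)-3-[2-(furan-3-yl)ethyl]-3,4-dimethylcyclohex-1-en-1-yl]methyl prop-2-ynoate | C#CC(=O)OCC1=C[C@@](C)(CCc2ccoc2)[C@H](C)CC1
F6 | step 7 | (5S,8R,9S,10S)-19-hydroxy-N-methoxy-N-methyl-15,16-epoxycleroda-1,3,13(16),14-tetraen-18-amide | C1=C[C@H]2[C@@](C)(CCc3ccoc3)[C@H](C)CC[C@@]2(CO)C(C(=O)N(C)OC)=C1
F7 | step 7 | (5S,8R,9S,10S)-19-acetoxy-N-methoxy-N-methyl-15,16-epoxycleroda-1,3,13(16),14-tetraen-18-amide | C1=C[C@H]2[C@@](C)(CCc3ccoc3)[C@H](C)CC[C@@]2(COC(C)=O)C(C(=O)N(C)OC)=C1
F8 | step 7 | (5S,8R,9S,10S)-19-acetoxy-15,16-epoxycleroda-1,3,13(16),14-tetraen-18-al | C1=C[C@H]2[C@@](C)(CCc3ccoc3)[C@H](C)CC[C@@]2(COC(C)=O)C(C=O)=C1
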